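## Retrosynthetic overview

- Target 18 ⇐ flavan 13: the dodecanoyl group goes onto ring D last by Friedel–Crafts acylation (the two free positions of the tribenzyloxyphenyl ring are equivalent), with ring A held as its C7 ester; the benzyl ethers are removed at the end.
- Flavan 13 ⇐ dienone 11: ring C is closed at O1–C8a. The structural feature used is that O1 sits on C8a of ring A, meta to the C7 hydroxyl and ortho to C4a. Before closure ring A is a para-alkylphenol whose two carbons flanking C4a are equivalent, so the C2 hydroxyl can add to the ring-A para-quinol methyl ether and methanol is then lost.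
- Dienone 11 ⇐ phenol 9 (PhI(OAc)2/MeOH, carbinol silylated) ⇐ diol 7 ⇐ ketone 6: C2 is set by asymmetric transfer hydrogenation, C4 by rhodium-catalysed 1,4-addition of boronic acid 5 to chalcone 4.
- Chalcone 4 ⇐ aldehyde 2 + ketone 3. Rings A, B and D are bought as arenes; ring C is the only ring formed (step 8).

Key step: step 8

Remarks and assumptions:
- Flavan numbering is used throughout: ring A is the benzo ring (C4a–C8a), ring B sits on C2, ring C is the pyran, ring D is the aryl group on C4.
- The descriptor of the later C4 is R in 6–9, S in 10–12 and R again from 13 on. These changes come only from CIP ranking; the centre is never touched.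
- Assumption: in step 3 the diene antipode is the one that places the aryl group on the Si face of the β-carbon. (S,S) is written; the mirror-image ligand is used if a small-scale run shows the opposite sense.

## Route

Step 1
Reactants: 1 2,4,6-trihydroxybenzaldehyde
Product: 2 2,4,6-tris(benzyloxy)benzaldehyde
Conditions: BnBr (3.6 equiv), K2CO3 (4.5 equiv), DMF, 60 °C
Reagents that add atoms: benzyl bromide, BrCc1ccccc1
Why: Williamson ether synthesis on all three phenols; the formyl group lowers the ring nucleophilicity, so O-benzylation should outrun C-benzylation.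

Step 2
Reactants: 2 2,4,6-tris(benzyloxy)benzaldehyde; 3 4'-(benzyloxy)acetophenone
Product: 4 (E)-1-[4-(benzyloxy)phenyl]-3-[2,4,6-tris(benzyloxy)phenyl]prop-2-en-1-one
Conditions: KOH (aq, 1.5 equiv), EtOH/THF, rt
Reagents that add atoms: none
Why: Claisen–Schmidt condensation of a non-enolisable aldehyde with an aryl methyl ketone; E1cB dehydration of the aldol should give the (E)-chalcone.

Step 3
Reactants: 4 (E)-chalcone; 5 4-hydroxyphenylboronic acid
Product: 6 (3R)-1-[4-(benzyloxy)phenyl]-3-(4-hydroxyphenyl)-3-[2,4,6-tris(benzyloxy)phenyl]propan-1-one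
Conditions: 5 (3 equiv), Rh(acac)(C2H4)2 (5 mol %), (S,S)-Ph-bod* [(1S,4S)-2,5-diphenylbicyclo[2.2.2]octa-2,5-diene] (5.5 mol %), KOH (0.5 equiv), dioxane/H2O 10:1, 50 °C
Reagents that add atoms: none
Why: Hayashi–Miyaura 1,4-addition: the aryl group passes from boron to monovalent rhodium and adds across the enone C=C, the C2-symmetric diene leaving one enantioface open, so that the 4-hydroxyphenyl group arrives on the Si face of the β-carbon and sets the (R)-diarylmethine centre (the later C4); the free phenol is tolerated in the aqueous basic medium and the excess of 5 offsets protodeboronation.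

Step 4
Reactants: 6 (3R)-phenol ketone
Product: 7 (1S,3R)-1-[4-(benzyloxy)phenyl]-3-(4-hydroxyphenyl)-3-[2,4,6-tris(benzyloxy)phenyl]propan-1-ol
Conditions: RuCl[(S,S)-TsDPEN](p-cymene) (2 mol %), HCO2H/Et3N 5:2, DMF, 40 °C
Reagents that add atoms: none
Why: Noyori–Ikariya asymmetric transfer hydrogenation: the Ru–H/N–H pair of the (S,S) catalyst delivers hydride to the Re face of the aryl ketone through the six-membered transition state with the arene–aryl CH–π contact, giving the (S)-carbinol (the later C2) under catalyst control without protection of the remote phenol.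

Step 5
Reactants: 7 (1S,3R)-phenol carbinol
Product: 9 4-[(1R,3S)-3-[4-(benzyloxy)phenyl]-3-[(tert-butyldimethylsilyl)oxy]-1-[2,4,6-tris(benzyloxy)phenyl]propyl]phenol, via bis-silyl ether 8 (not isolated)
Conditions: TBSCl (2.5 equiv), imidazole, DMF, rt; then K2CO3, MeOH, rt
Reagents that add atoms: tert-butyldimethylsilyl chloride, CC(C)(C)[Si](C)(C)Cl
Why: Silylation of both hydroxyls followed by selective methanolysis of the aryl silyl ether, which has a phenoxide leaving group, while the secondary alkyl silyl ether should stay in place.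

Step 6
Reactants: 9 silyl-protected phenol
Product: 10 4-[(1S,3S)-3-[4-(benzyloxy)phenyl]-3-[(tert-butyldimethylsilyl)oxy]-1-[2,4,6-tris(benzyloxy)phenyl]propyl]-4-methoxycyclohexa-2,5-dien-1-one
Conditions: PhI(OAc)2 (1.1 equiv), MeOH/CH2Cl2 4:1, 0 °C, short reaction time, NaHCO3 quench
Reagents that add atoms: methanol, CO
Why: Oxidative dearomatisation of a para-alkylphenol by trivalent iodine: the phenol oxygen binds to iodine, methanol attacks the para carbon as iodobenzene leaves and the quinol methyl ether forms, while the silyl ether keeps the carbinol from closing a spiro tetrahydrofuran at the ipso carbon.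

Step 7
Reactants: 10 silyl-protected quinol ether
Product: 11 4-[(1S,3S)-3-[4-(benzyloxy)phenyl]-3-hydroxy-1-[2,4,6-tris(benzyloxy)phenyl]propyl]-4-methoxycyclohexa-2,5-dien-1-one
Conditions: Bu4NF (1.5 equiv), AcOH (1.5 equiv), THF, 0 °C to rt; crude material used at once
Reagents that add atoms: none
Why: Fluoride cleavage of the silyl ether, buffered with acetic acid so that the free carbinol is obtained largely uncyclised; any portion that has already closed converges in step 8.

Step 8
Reactants: 11 hydroxy dienone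
Product: 13 (2S,4R)-2-[4-(benzyloxy)phenyl]-4-[2,4,6-tris(benzyloxy)phenyl]chroman-7-ol, via cis-fused methoxy enone 12 (not isolated)
Conditions: DBU (0.2 equiv), CH2Cl2, 0 °C to rt; then TsOH·H2O (0.5 equiv), rt, short time
Reagents that add atoms: none
Why: DBU generates the C2 alkoxide, which adds in a 6-exo-trig oxa-Michael reaction to one of the two β-carbons of the cross-conjugated dienone and closes ring C through the new O1–C8a bond as the cis-fused enone 12; TsOH then enolises the ketone towards C8, ionises the doubly allylic C4a–OMe bond, and the resulting arenium ion loses the C8a proton, so that ring A returns as a phenol with its hydroxyl para to C4a (C7) and the ether oxygen ortho to C4a. The closest known reaction type is the oxidative dearomatisation, intramolecular oxa-Michael addition and eliminative rearomatisation of para-alkylphenols that gives meta-oxygenated phenols and chromans. No lasting stereocentre is created: C4a and C8a of 12 become sp2 again, and C2 and C4 stay as set because only the O–H bond of the carbinol reacts. The selectivity needed is positional, and it is secured by the symmetry of the para-quinol: the two enone arms are diastereotopic but end in the same aromatic ring, and the six-membered closure onto a β-carbon is the only path open once the ipso carbon is quaternary. The base stage comes first so that the acid meets the adduct and not the free dienone, which should keep dienone–phenol rearrangement and loss of the ring-D-stabilised benzylic cation in the background.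

Step 9
Reactants: 13 flavan-7-ol; 14 dodecanoyl chloride
Product: 15 (2S,4R)-2-[4-(benzyloxy)phenyl]-4-[2,4,6-tris(benzyloxy)phenyl]chroman-7-yl dodecanoate
Conditions: 14 (1.2 equiv), Et3N, DMAP (cat.), CH2Cl2, 0 °C
Reagents that add atoms: none
Why: Nucleophilic acyl substitution at the phenol; the ester makes ring A less nucleophilic than an ether would and removes the para-oxygen assistance to C4 ionisation before the Lewis-acid step.

Step 10
Reactants: 15 C7 dodecanoate; 14 dodecanoyl chloride
Product: 16 (2S,4R)-2-[4-(benzyloxy)phenyl]-4-[2,4,6-tris(benzyloxy)-3-dodecanoylphenyl]chroman-7-yl dodecanoate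
Conditions: 14 (1.5 equiv), SnCl4 (1.5 equiv), CH2Cl2, −78 to −30 °C, cold NaHCO3 quench
Reagents that add atoms: none
Why: Friedel–Crafts acylation: ring D carries three alkoxy groups ortho or para to its two equivalent free positions and should react far faster than the ester-deactivated ring A or ring B, the first acyl group stops a second acylation, and a benzyl group lost next to the new ketone would converge in step 12.

Step 11
Reactants: 16 keto ester
Product: 17 1-[2,4,6-tris(benzyloxy)-3-[(2S,4R)-2-[4-(benzyloxy)phenyl]-7-hydroxychroman-4-yl]phenyl]dodecan-1-one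
Conditions: K2CO3, MeOH/THF, rt
Reagents that add atoms: none
Why: Base-mediated transesterification of the aryl ester with methanol; the hindered aryl ketone and the benzyl ethers should not react.

Step 12
Reactants: 17 tetrabenzyl ether
Product: 18 (+)-myristinin A, 1-[2,4,6-trihydroxy-3-[(2S,4R)-7-hydroxy-2-(4-hydroxyphenyl)chroman-4-yl]phenyl]dodecan-1-one
Conditions: H2 (1 atm), Pd/C (10 %), EtOAc/MeOH, rt, stopped on full debenzylation
Reagents that add atoms: none
Why: Hydrogenolysis of four benzyl aryl ethers; under these mild conditions the diaryl-substituted C4, the C2–O1 bond and the chelated aryl ketone should survive, as they do in the debenzylation of benzylated flavans.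

## Compound list

1 | 2,4,6-trihydroxybenzaldehyde | O=Cc1c(O)cc(O)cc1O | starting material
2 | 2,4,6-tris(benzyloxy)benzaldehyde | O=Cc1c(OCc2ccccc2)cc(OCc2ccccc2)cc1OCc1ccccc1 | intermediate
3 | 4'-(benzyloxy)acetophenone | CC(=O)c1ccc(OCc2ccccc2)cc1 | starting material
4 | (E)-1-[4-(benzyloxy)phenyl]-3-[2,4,6-tris(benzyloxy)phenyl]prop-2-en-1-one | O=C(/C=C/c1c(OCc2ccccc2)cc(OCc2ccccc2)cc1OCc1ccccc1)c1ccc(OCc2ccccc2)cc1 | intermediate
5 | 4-hydroxyphenylboronic acid | OB(O)c1ccc(O)cc1 | starting material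
6 | (3R)-1-[4-(benzyloxy)phenyl]-3-(4-hydroxyphenyl)-3-[2,4,6-tris(benzyloxy)phenyl]propan-1-one | c1ccccc1COc1cc(OCc2ccccc2)cc(OCc2ccccc2)c1[C@@H](c1ccc(O)cc1)CC(=O)c1ccc(OCc2ccccc2)cc1 | intermediate
7 | (1S,3R)-1-[4-(benzyloxy)phenyl]-3-(4-hydroxyphenyl)-3-[2,4,6-tris(benzyloxy)phenyl]propan-1-ol | c1ccccc1COc1cc(OCc2ccccc2)cc(OCc2ccccc2)c1[C@@H](c1ccc(O)cc1)C[C@@H](c1ccc(OCc2ccccc2)cc1)O | intermediate
8 | bis(tert-butyldimethylsilyl) ether of 7 (phenol and carbinol both silylated) | c1ccccc1COc1cc(OCc2ccccc2)cc(OCc2ccccc2)c1[C@@H](c1ccc(O[Si](C)(C)C(C)(C)C)cc1)C[C@@H](c1ccc(OCc2ccccc2)cc1)O[Si](C)(C)C(C)(C)C | intermediate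
9 | 4-[(1R,3S)-3-[4-(benzyloxy)phenyl]-3-[(tert-butyldimethylsilyl)oxy]-1-[2,4,6-tris(benzyloxy)phenyl]propyl]phenol | c1ccccc1COc1cc(OCc2ccccc2)cc(OCc2ccccc2)c1[C@@H](c1ccc(O)cc1)C[C@@H](c1ccc(OCc2ccccc2)cc1)O[Si](C)(C)C(C)(C)C | intermediate
10 | 4-[(1S,3S)-3-[4-(benzyloxy)phenyl]-3-[(tert-butyldimethylsilyl)oxy]-1-[2,4,6-tris(benzyloxy)phenyl]propyl]-4-methoxycyclohexa-2,5-dien-1-one | c1ccccc1COc1cc(OCc2ccccc2)cc(OCc2ccccc2)c1[C@@H](C1(OC)C=CC(=O)C=C1)C[C@@H](c1ccc(OCc2ccccc2)cc1)O[Si](C)(C)C(C)(C)C | intermediate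
11 | 4-[(1S,3S)-3-[4-(benzyloxy)phenyl]-3-hydroxy-1-[2,4,6-tris(benzyloxy)phenyl]propyl]-4-methoxycyclohexa-2,5-dien-1-one | c1ccccc1COc1cc(OCc2ccccc2)cc(OCc2ccccc2)c1[C@@H](C1(OC)C=CC(=O)C=C1)C[C@@H](c1ccc(OCc2ccccc2)cc1)O | intermediate
12 | (2S,4S)-2-[4-(benzyloxy)phenyl]-4a-methoxy-4-[2,4,6-tris(benzyloxy)phenyl]-2,3,4,4a,8,8a-hexahydro-7H-chromen-7-one (cis-fused, both C4a/C8a diastereomers) | c1ccccc1COc1cc(OCc2ccccc2)cc(OCc2ccccc2)c1[C@@H](C1(OC)C=CC(=O)CC13)C[C@@H](c1ccc(OCc2ccccc2)cc1)O3 | intermediate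
13 | (2S,4R)-2-[4-(benzyloxy)phenyl]-4-[2,4,6-tris(benzyloxy)phenyl]chroman-7-ol (2,4-trans) | c1ccccc1COc1cc(OCc2ccccc2)cc(OCc2ccccc2)c1[C@@H]1C[C@@H](c2ccc(OCc3ccccc3)cc2)Oc2cc(O)ccc12 | intermediate
14 | dodecanoyl chloride | CCCCCCCCCCCC(=O)Cl | starting material
15 | (2S,4R)-2-[4-(benzyloxy)phenyl]-4-[2,4,6-tris(benzyloxy)phenyl]chroman-7-yl dodecanoate | c1ccccc1COc1cc(OCc2ccccc2)cc(OCc2ccccc2)c1[C@@H]1C[C@@H](c2ccc(OCc3ccccc3)cc2)Oc2cc(OC(=O)CCCCCCCCCCC)ccc12 | intermediate
16 | (2S,4R)-2-[4-(benzyloxy)phenyl]-4-[2,4,6-tris(benzyloxy)-3-dodecanoylphenyl]chroman-7-yl dodecanoate | c1ccccc1COc1c(C(=O)CCCCCCCCCCC)c(OCc2ccccc2)cc(OCc2ccccc2)c1[C@@H]1C[C@@H](c2ccc(OCc3ccccc3)cc2)Oc2cc(OC(=O)CCCCCCCCCCC)ccc12 | intermediate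
17 | 1-[2,4,6-tris(benzyloxy)-3-[(2S,4R)-2-[4-(benzyloxy)phenyl]-7-hydroxychroman-4-yl]phenyl]dodecan-1-one | c1ccccc1COc1c(C(=O)CCCCCCCCCCC)c(OCc2ccccc2)cc(OCc2ccccc2)c1[C@@H]1C[C@@H](c2ccc(OCc3ccccc3)cc2)Oc2cc(O)ccc12 | intermediate
18 | (+)-myristinin A | CCCCCCCCCCCC(=O)c1c(O)cc(O)c([C@@H]2C[C@@H](c3ccc(O)cc3)Oc3cc(O)ccc32)c1O | target

## Step count

Total: 12 steps. Longest linear sequence: 12 steps (1 to 18).

## Steps most likely to fail

**Step 6 (oxidative dearomatisation).** Three things may go wrong: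
- The oxidised phenol may lose the C4 benzylic proton and form a quinone methide, which methanol would capture at C4 and so erase that stereocentre.
- The oxidant may attack the trialkoxy ring D.
- The ring-D-stabilised benzylic cation may be expelled from the dienone.

The fallback replaces the cationic oxidation by singlet-oxygen dearomatisation, which needs no carbinol protection. It sets out from 7. KHSO5 (as 2KHSO5·KHSO4·K2SO4) with NaHCO3 in MeCN/H2O should give the para-peroxyquinol F1. Me2S should reduce it to the para-quinol F2. DBU should close F2 to the bicyclic hydroxy enone F3, and TsOH·H2O should then remove water and bring the material back to the route at 13.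

**Step 8 (oxa-Michael addition and rearomatisation).** The acid stage may break bonds at C4, either by loss of the benzylic cation from unreacted dienone or by retro-Friedel–Crafts cleavage of the electron-rich flavan. The oxa-Michael adduct may also revert and leave the dienone open to dienone–phenol rearrangement.

The fallback abandons the dearomatisation and forms the C4–ring D bond last, by the established alkylation of an acylphloroglucinol with a flavan-4-yl cation. It sets out from 14 and returns at 18.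
- Friedel–Crafts acylation of phloroglucinol with 14 (AlCl3, PhNO2/CH2Cl2) should give 1-(2,4,6-trihydroxyphenyl)dodecan-1-one F4.
- Purchased 7-hydroxychromone is benzylated (BnBr, K2CO3) to 7-(benzyloxy)chromone F5.
- Pd(OCOCF3)2 with a tert-butyl pyridine–oxazoline ligand (antipode chosen for 2S) should add 4-(benzyloxy)phenylboronic acid to F5 and give the (2S)-flavanone F6.
- NaBH4 should give the flavan-4-ol F7.
- Acid (TsOH·H2O or BF3·OEt2, CH2Cl2, low temperature) should ionise C4 of F7, and F4 should attack anti to the C2 aryl group to give the 2,4-trans di-O-benzyl myristinin A F8.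
- Hydrogenolysis over Pd/C then gives 18.

**Step 3 (rhodium-catalysed 1,4-addition).** Insertion at a β-carbon flanked by two ortho benzyloxy groups may be slow, protodeboronation of the electron-rich boronic acid may outpace addition, and enantioface discrimination may be weak.

The fallback sets C4 by auxiliary control. It sets out from 2 and returns at 6.
- Knoevenagel–Doebner condensation with malonic acid (pyridine, piperidine, heat) should give the cinnamic acid F9.
- Its mixed pivalic anhydride is coupled with lithiated (4S)-4-phenyloxazolidin-2-one to give the N-enoyl imide F10.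
- 4-(TBSO)C6H4MgBr with CuBr·SMe2 in THF should add to the magnesium-chelated syn-s-cis imide anti to the auxiliary phenyl group, which is the Si face of the β-carbon, giving the adduct F11.
- MeNH(OMe)·HCl with AlMe3 should give the Weinreb amide F12 and release the auxiliary.
- 4-(BnO)C6H4MgBr should give the silyl-protected ketone F13.
- Bu4NF should free the phenol and return the material to the route at 6.

## Further compounds

F1 | step 6 | 4-hydroperoxy-4-[(1S,3S)-3-[4-(benzyloxy)phenyl]-3-hydroxy-1-[2,4,6-tris(benzyloxy)phenyl]propyl]cyclohexa-2,5-dien-1-one | c1ccccc1COc1cc(OCc2ccccc2)cc(OCc2ccccc2)c1[C@@H](C1(OO)C=CC(=O)C=C1)C[C@@H](c1ccc(OCc2ccccc2)cc1)O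
F2 | step 6 | 4-hydroxy-4-[(1S,3S)-3-[4-(benzyloxy)phenyl]-3-hydroxy-1-[2,4,6-tris(benzyloxy)phenyl]propyl]cyclohexa-2,5-dien-1-one | c1ccccc1COc1cc(OCc2ccccc2)cc(OCc2ccccc2)c1[C@@H](C1(O)C=CC(=O)C=C1)C[C@@H](c1ccc(OCc2ccccc2)cc1)O
F3 | step 6 | (2S,4S)-2-[4-(benzyloxy)phenyl]-4a-hydroxy-4-[2,4,6-tris(benzyloxy)phenyl]-2,3,4,4a,8,8a-hexahydro-7H-chromen-7-one | c1ccccc1COc1cc(OCc2ccccc2)cc(OCc2ccccc2)c1[C@@H](C1(O)C=CC(=O)CC13)C[C@@H](c1ccc(OCc2ccccc2)cc1)O3
F4 | step 8 | 1-(2,4,6-trihydroxyphenyl)dodecan-1-one | CCCCCCCCCCCC(=O)c1c(O)cc(O)cc1O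
F5 | step 8 | 7-(benzyloxy)-4H-chromen-4-one | O=c1ccoc2cc(OCc3ccccc3)ccc12
F6 | step 8 | (2S)-7-(benzyloxy)-2-[4-(benzyloxy)phenyl]chroman-4-one | O=C1C[C@@H](c2ccc(OCc3ccccc3)cc2)Oc2cc(OCc3ccccc3)ccc12
F7 | step 8 | (2S,4S)-7-(benzyloxy)-2-[4-(benzyloxy)phenyl]chroman-4-ol | O[C@H]1C[C@@H](c2ccc(OCc3ccccc3)cc2)Oc2cc(OCc3ccccc3)ccc12
F8 | step 8 | 1-[3-[(2S,4R)-7-(benzyloxy)-2-[4-(benzyloxy)phenyl]chroman-4-yl]-2,4,6-trihydroxyphenyl]dodecan-1-one | CCCCCCCCCCCC(=O)c1c(O)cc(O)c([C@@H]2C[C@@H](c3ccc(OCc4ccccc4)cc3)Oc3cc(OCc4ccccc4)ccc32)c1O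
F9 | step 3 | (2E)-3-[2,4,6-tris(benzyloxy)phenyl]prop-2-enoic acid | OC(=O)/C=C/c1c(OCc2ccccc2)cc(OCc2ccccc2)cc1OCc1ccccc1
F10 | step 3 | (4S)-4-phenyl-3-[(2E)-3-[2,4,6-tris(benzyloxy)phenyl]prop-2-enoyl]-1,3-oxazolidin-2-one | O=C(/C=C/c1c(OCc2ccccc2)cc(OCc2ccccc2)cc1OCc1ccccc1)N1C(=O)OC[C@@H]1c1ccccc1
F11 | step 3 | (4S)-3-[(3R)-3-[4-[(tert-butyldimethylsilyl)oxy]phenyl]-3-[2,4,6-tris(benzyloxy)phenyl]propanoyl]-4-phenyl-1,3-oxazolidin-2-one | c1ccccc1COc1cc(OCc2ccccc2)cc(OCc2ccccc2)c1[C@@H](c1ccc(O[Si](C)(C)C(C)(C)C)cc1)CC(=O)N1C(=O)OC[C@@H]1c1ccccc1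
F12 | step 3 | (3R)-3-[4-[(tert-butyldimethylsilyl)oxy]phenyl]-N-methoxy-N-methyl-3-[2,4,6-tris(benzyloxy)phenyl]propanamide | c1ccccc1COc1cc(OCc2ccccc2)cc(OCc2ccccc2)c1[C@@H](c1ccc(O[Si](C)(C)C(C)(C)C)cc1)CC(=O)N(C)OC
F13 | step 3 | (3R)-1-[4-(benzyloxy)phenyl]-3-[4-[(tert-butyldimethylsilyl)oxy]phenyl]-3-[2,4,6-tris(benzyloxy)phenyl]propan-1-one | c1ccccc1COc1cc(OCc2ccccc2)cc(OCc2ccccc2)c1[C@@H](c1ccc(O[Si](C)(C)C(C)(C)C)cc1)CC(=O)c1ccc(OCc2ccccc2)cc1
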